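At 2.5 h the flask is read, so the question is whether its solid substrate lasts that long.

| flask | solid substrate | reagent | remark | time |
|---|---|---|---|---|
| Sunday's | 20 mM | 24 mM | the very flask that is asked about, followed so far |  |
| flask | 20 mM | 24.0 mM |  | 2.5 h |
Sunday's run (percent of the solid substrate charged)

| time / min | solid substrate / % | isomer of the product / % | solid product / % | target / % |
|---|---|---|---|---|
| 6.00 | 95 | 1 | 0 | 2 |
| 15.0 | 90 | 0 | 2 | 6 |
| 30.0 | 82 | 1 | 10 | 16 |
| 50.0 | 68 | 0 | 23 | 27 |

(standard deviation of a reading: 1.5 percentage points)
- amounts and yields of target count solid product too
- given per volume of solution although it is solid: solid substrate, solid product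
- at the start none of the solid substrate is in solution
- as a choice and as an amount asked, solid substrate means what is still solid
1. the species that holds most of what was charged as solid substrate, at 2.5 h (solid substrate / target / solid product / isomer of the product)
2. the largest share itself, whichever of these holds it, in percent of the solid substrate charged

Sunday's run is this flask followed so far, and its readings form a ladder. First comes the falling out of target: at 50.0 min, dissolved target (target less solid product) reads 4 percentage points, less than the 23 % of solid product. Next comes the reaction: the 5.00 % unread at that time is taken as dissolved substrate, less than target. With [dissolved substrate] this low, the readings of the solid fit zero order within their scatter: the loss reads 0.108 mM min⁻¹ early and 0.140 mM min⁻¹ later. Below these, the isomer of the product reads 0 % at 50.0 min.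

Across the run, solid substrate goes at 0.123 mM min⁻¹. A charge divided by that rate gives 2.72 h for the solid, its charge lifetime; for reagent it gives 3.26 h, which is longer. The time asked is shorter than the solid's lifetime, so this reckoning leaves 7.95 % as solid and, with the unread share unchanged, 87.0 % as target, solid product included.

The forecast gives target at 80 %, lower than this reckoning, with about 15 % of substrate left: “I expect something in between”.

The flask gives target at 79.4 %, with solid substrate at 8.93 % against the reckoned 7.95 %, and dissolved substrate at 10.8 %.

    solid substrate ⇌ dissolved substrate, rate k1*(cs1 - [dissolved substrate]) while solid is left; crystals form when [dissolved substrate] > cs1 (solubility = 8.80 mM, k = 0.0160 min⁻¹)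
    dissolved substrate + reagent → target (k = 7.20 L mol⁻¹ min⁻¹)
    solid product ⇌ target, rate k3*(cs3 - [target]) while solid is left; crystals form when [target] > cs3 (solubility = 0.560 mM, k = 0.250 min⁻¹)
    reagent ⇌ dormant form (K = 2.80, k = 0.00120 min⁻¹)
    target ⇌ isomer of the product (K = 3.60, k = 0.00120 min⁻¹)

The neighbouring flask charges 6.0 mM of reagent, 0.300 equiv, with the other charges and the time held. Reckoned at the rate of Sunday's run, its reagent lifetime is 0.815 h, shorter than the solid's, so reagent is expected to be the limiting reagent in that flask. At 2.50 h that flask keeps 1.52 % of its reagent, with target at 27.1 % and dissolved substrate at 32.9 %, and solid substrate holds most, at 39.4 %.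

The data are simulated with constants of no real substance; scatter was added.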